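1) Ring B, the 2,3-dimethoxy-1,4-benzoquinone, is closed last by thermal ring expansion (Moore rearrangement) of a 4-alkynyl-4-hydroxy-2,3-dimethoxycyclobutenone. This temporary four-membered ring is consumed by the step itself, and only a MOM cleavage follows.
2) Enabling feature: the contiguous ring-B unit C(=O)-C(OMe)=C(OMe)-C(=O) is the carbon skeleton of dimethyl squarate. The remaining edge C(chroman-3-yl)=CH is a terminal alkyne on the sp3 carbon C3 of ring C. This secondary alkyl carbon does not stabilise a radical, so it steers six-ring closure, and the ring hydrogen comes from the carbinol OH.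
3) The cyclobutenone comes from dimethyl squarate plus a lithium acetylide. The acetylide is released from the 1,1-dibromoalkene (Corey-Fuchs) of (R)-chroman-3-carbaldehyde.
4) The C3 stereocentre comes from Ru/H8-BINAP hydrogenation of the 2H-chromene-3-carboxylic acid. Ring C comes from oxa-Michael/aldol annulation of a salicylaldehyde with acrolein.
5) Ring A is bought as 2,3,4-trimethoxybenzaldehyde and re-patterned by Dakin oxidation, ortho-formylation, relayed demethylation and mono-MOM protection. Ring order: A (bought), C (step 5), B (step 12).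

Key step: step 12

Assumption: the stereocentre C3 of the given SMILES is read as S. The carbinol carbon of the squarate adduct forms as a mixture of epimers and is drawn without configuration, because the key step turns it into a carbonyl carbon.

Step 1
Reactants: 1 2,3,4-trimethoxybenzaldehyde
Product: 3 2,3,4-trimethoxyphenol, via aryl formate 2 (not isolated)
Conditions: 30% aq H2O2, cat. H2SO4, MeOH, rt
Reagents that add atoms: hydrogen peroxide (OO)
Why: Acid-catalysed Dakin oxidation (Baeyer-Villiger type), in which the electron-rich aryl group migrates to oxygen and formate 2 is methanolysed in the same flask.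

Step 2
Reactants: 3 2,3,4-trimethoxyphenol
Product: 4 2-hydroxy-3,4,5-trimethoxybenzaldehyde
Conditions: MgCl2, Et3N, (CH2O)n, MeCN, reflux; then 1 M HCl
Reagents that add atoms: paraformaldehyde, counted as formaldehyde (C=O)
Why: Casnati-Skattebøl ortho-formylation, in which the magnesium phenoxide delivers formaldehyde to the only free ortho carbon and a second formaldehyde takes up hydride to give the salicylaldehyde.

Step 3
Reactants: 4 2-hydroxy-3,4,5-trimethoxybenzaldehyde
Product: 6 2,3-dihydroxy-4,5-dimethoxybenzaldehyde, via cyclic chloroborate 5 (not isolated)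
Conditions: BCl3 (2 equiv), CH2Cl2, -20 °C to rt; then H2O
Reagents that add atoms: none
Why: Chelation-relayed Lewis acid demethylation, in which boron held on the C2 phenoxide reaches only the neighbouring C3 methoxy group and the five-membered borate 5 drives the cleavage, as in the known conversions of 2,3,4-trimethoxybenzaldehyde into 2,3-dihydroxy-4-methoxybenzaldehyde and of 5-hydroxy-6-methoxyflavones into 5,6-dihydroxyflavones.

Step 4
Reactants: 6 2,3-dihydroxy-4,5-dimethoxybenzaldehyde
Product: 8 2-hydroxy-4,5-dimethoxy-3-(methoxymethoxy)benzaldehyde, via disodium dianion 7 (not isolated)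
Conditions: NaH (2.1 equiv), THF-DMF, 0 °C; MOMCl (1.0 equiv), 0 °C; then aq NH4Cl
Reagents that add atoms: chloromethyl methyl ether (COCCl)
Why: Regioselective mono-O-alkylation of a catechol dianion (Williamson type), because in 7 the C2 phenoxide is delocalised into and chelated by the formyl group, so the more basic C3 phenoxide takes the single equivalent of MOMCl.

Step 5
Reactants: 8 2-hydroxy-4,5-dimethoxy-3-(methoxymethoxy)benzaldehyde; 9 acrolein
Product: 10 6,7-dimethoxy-8-(methoxymethoxy)-2H-chromene-3-carbaldehyde
Conditions: K2CO3, 1,4-dioxane, reflux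
Reagents that add atoms: none
Why: Domino oxa-Michael addition/intramolecular aldol condensation of a salicylaldehyde with acrolein, the standard entry to 2H-chromene-3-carbaldehydes, closes ring C and is pulled forward by the irreversible dehydration.

Step 6
Reactants: 10 6,7-dimethoxy-8-(methoxymethoxy)-2H-chromene-3-carbaldehyde
Product: 11 6,7-dimethoxy-8-(methoxymethoxy)-2H-chromene-3-carboxylic acid
Conditions: NaClO2, NaH2PO4, 2-methyl-2-butene, t-BuOH-H2O, rt
Reagents that add atoms: sodium chlorite ([Na+].[O-]Cl=O)
Why: Pinnick oxidation takes the enal to the acid without touching the alkene, the MOM ether or the electron-rich arene, because the alkene scavenger removes the chlorinating by-product.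

Step 7
Reactants: 11 6,7-dimethoxy-8-(methoxymethoxy)-2H-chromene-3-carboxylic acid
Product: 12 (R)-6,7-dimethoxy-8-(methoxymethoxy)chroman-3-carboxylic acid
Conditions: Ru(OAc)2[(S)-H8-BINAP] (1 mol %), H2 (4 atm), MeOH, rt
Reagents that add atoms: none
Why: Noyori-type carboxylate-directed asymmetric hydrogenation of a trisubstituted alpha,beta-unsaturated acid, in which 11 binds to ruthenium as carboxylate and has the same alkene geometry as tiglic and (E)-2-methylcinnamic acid (beta substituent trans to CO2H), so the (S)-ligand that reduces those to the (S)-acids should deliver hydrogen to the same face, which here is named R because the OCH2 group outranks the benzylic CH2.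

Step 8
Reactants: 12 (R)-6,7-dimethoxy-8-(methoxymethoxy)chroman-3-carboxylic acid
Product: 13 (S)-[6,7-dimethoxy-8-(methoxymethoxy)chroman-3-yl]methanol
Conditions: BH3·THF, THF, 0 °C to rt; then H2O
Reagents that add atoms: none
Why: Chemoselective borane reduction of a carboxylic acid via the acyloxyborane is non-basic, so C3 is not epimerised (the descriptor changes by priority only) and the acetal and methyl ethers are inert.

Step 9
Reactants: 13 (S)-[6,7-dimethoxy-8-(methoxymethoxy)chroman-3-yl]methanol
Product: 14 (R)-6,7-dimethoxy-8-(methoxymethoxy)chroman-3-carbaldehyde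
Conditions: Dess-Martin periodinane, CH2Cl2, 0 °C to rt
Reagents that add atoms: none
Why: Dess-Martin oxidation is base-free and stops at the aldehyde, which avoids enolisation and retro-oxa-Michael opening of this beta-aryloxy aldehyde, so C3 is kept.

Step 10
Reactants: 14 (R)-6,7-dimethoxy-8-(methoxymethoxy)chroman-3-carbaldehyde
Product: 15 (S)-3-(2,2-dibromovinyl)-6,7-dimethoxy-8-(methoxymethoxy)chroman
Conditions: CBr4, PPh3, CH2Cl2, 0 °C
Reagents that add atoms: carbon tetrabromide (BrC(Br)(Br)Br)
Why: Ramirez/Corey-Fuchs dibromoolefination, in which the non-basic ylide adds to the aldehyde faster than it could enolise it, so the alpha stereocentre is carried over unchanged.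

Step 11
Reactants: 15 (S)-3-(2,2-dibromovinyl)-6,7-dimethoxy-8-(methoxymethoxy)chroman; 16 dimethyl squarate
Product: 18 4-{[(S)-6,7-dimethoxy-8-(methoxymethoxy)chroman-3-yl]ethynyl}-4-hydroxy-2,3-dimethoxycyclobut-2-en-1-one (both carbinol epimers), via lithium acetylide 17 (not isolated)
Conditions: n-BuLi (2.1 equiv), THF, -78 to 0 °C; cannulated into 16, THF, -78 °C; aq NH4Cl at -78 °C
Reagents that add atoms: none
Why: The second stage of the Corey-Fuchs sequence (Br/Li exchange, Fritsch-Buttenberg-Wiechell type shift, deprotonation) gives acetylide 17, which adds 1,2 to one of the two equivalent carbonyl groups of 16 at low temperature, and the uncontrolled carbinol centre is erased in step 12.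

Step 12
Reactants: 18 4-{[(S)-6,7-dimethoxy-8-(methoxymethoxy)chroman-3-yl]ethynyl}-4-hydroxy-2,3-dimethoxycyclobut-2-en-1-one
Product: 21 2,3-dimethoxy-5-[(S)-6,7-dimethoxy-8-(methoxymethoxy)chroman-3-yl]-1,4-benzoquinone, via vinylketene 19 (not isolated), via diradical 20 (not isolated)
Conditions: p-xylene (0.01 M, degassed), 138 °C
Reagents that add atoms: none
Why: Heating opens the cyclobutenone by conrotatory 4π electrocyclic ring opening in which the donor hydroxyl group rotates outward, so the alkynyl group turns inward and lies next to the ketene carbon of 19. The ketene carbon then bonds to the distal alkyne carbon, the one that carries C3 of the chroman, in a 6-endo-dig closure that gives the aromatic phenoxyl/aryl sigma diradical 20, and transfer of the hydroxyl hydrogen to the neighbouring ring carbon radical delivers ring B directly at the quinone oxidation level. This is the Moore rearrangement of 4-alkynyl-4-hydroxycyclobutenones, and its closest precedents are 4-(alk-1-ynyl)-4-hydroxy-2,3-dimethoxycyclobutenones bearing plain alkyl chains. No new stereocentre arises: the carbinol centre becomes a carbonyl carbon, which makes the epimer mixture harmless, and C3 lies outside the pericyclic and radical array and should keep its S configuration under these neutral conditions. The step needs six-ring over five-ring (5-exo-dig) closure, which the secondary alkyl, not radical-stabilising, alkyne substituent secures, and its regiochemistry is fixed because the alkyl-bearing carbon must end next to the former ketene carbonyl and the hydrogen next to the former carbinol carbon. High dilution in degassed solvent suppresses bimolecular trapping of ketene and diradical.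

Step 13
Reactants: 21 2,3-dimethoxy-5-[(S)-6,7-dimethoxy-8-(methoxymethoxy)chroman-3-yl]-1,4-benzoquinone
Product: 22 5-[(S)-8-hydroxy-6,7-dimethoxychroman-3-yl]-2,3-dimethoxy-1,4-benzoquinone (target)
Conditions: p-TsOH·H2O (cat.), MeOH-CH2Cl2, 35 °C
Reagents that add atoms: none
Why: Acid-catalysed acetal exchange of a phenolic MOM ether, in which methanol traps the methoxymethyl cation before it can attack ring A, methoxy exchange at the quinone is degenerate in methanol, and C3 is not touched.

Compound list
1 | 2,3,4-trimethoxybenzaldehyde | COc1ccc(C=O)c(OC)c1OC | starting material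
2 | 2,3,4-trimethoxyphenyl formate (not isolated) | COc1ccc(OC=O)c(OC)c1OC | intermediate
3 | 2,3,4-trimethoxyphenol | COc1ccc(O)c(OC)c1OC | intermediate
4 | 2-hydroxy-3,4,5-trimethoxybenzaldehyde | COc1cc(C=O)c(O)c(OC)c1OC | intermediate
5 | 2-chloro-6,7-dimethoxy-1,3,2-benzodioxaborole-4-carbaldehyde (cyclic chloroborate, not isolated) | COc1cc(C=O)c2OB(Cl)Oc2c1OC | intermediate
6 | 2,3-dihydroxy-4,5-dimethoxybenzaldehyde | COc1cc(C=O)c(O)c(O)c1OC | intermediate
7 | disodium 3-formyl-5,6-dimethoxybenzene-1,2-diolate (not isolated) | [Na+].[Na+].COc1cc(C=O)c([O-])c([O-])c1OC | intermediate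
8 | 2-hydroxy-4,5-dimethoxy-3-(methoxymethoxy)benzaldehyde | COCOc1c(O)c(C=O)cc(OC)c1OC | intermediate
9 | acrolein | C=CC=O | starting material
10 | 6,7-dimethoxy-8-(methoxymethoxy)-2H-chromene-3-carbaldehyde | O=CC1=Cc2cc(OC)c(OC)c(OCOC)c2OC1 | intermediate
11 | 6,7-dimethoxy-8-(methoxymethoxy)-2H-chromene-3-carboxylic acid | OC(=O)C1=Cc2cc(OC)c(OC)c(OCOC)c2OC1 | intermediate
12 | (R)-6,7-dimethoxy-8-(methoxymethoxy)chroman-3-carboxylic acid | OC(=O)[C@H]1COc2c(cc(OC)c(OC)c2OCOC)C1 | intermediate
13 | (S)-[6,7-dimethoxy-8-(methoxymethoxy)chroman-3-yl]methanol | OC[C@H]1COc2c(cc(OC)c(OC)c2OCOC)C1 | intermediate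
14 | (R)-6,7-dimethoxy-8-(methoxymethoxy)chroman-3-carbaldehyde | O=C[C@H]1COc2c(cc(OC)c(OC)c2OCOC)C1 | intermediate
15 | (S)-3-(2,2-dibromovinyl)-6,7-dimethoxy-8-(methoxymethoxy)chroman | BrC(Br)=C[C@H]1COc2c(cc(OC)c(OC)c2OCOC)C1 | intermediate
16 | dimethyl squarate (3,4-dimethoxycyclobut-3-ene-1,2-dione) | COC1=C(OC)C(=O)C1=O | starting material
17 | lithium acetylide of (S)-3-ethynyl-6,7-dimethoxy-8-(methoxymethoxy)chroman (not isolated) | [Li]C#C[C@H]1COc2c(cc(OC)c(OC)c2OCOC)C1 | intermediate
18 | 4-{[(S)-6,7-dimethoxy-8-(methoxymethoxy)chroman-3-yl]ethynyl}-4-hydroxy-2,3-dimethoxycyclobut-2-en-1-one, both carbinol epimers | COC1=C(OC)C(O)(C#C[C@H]2COc3c(cc(OC)c(OC)c3OCOC)C2)C1=O | intermediate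
19 | (Z)-4-hydroxy-2,3-dimethoxy-6-[(S)-chroman-3-yl]hexa-1,3-dien-5-yn-1-one, chroman substituted as in 18 (vinylketene, not isolated) | O=C=C(OC)/C(OC)=C(/O)C#C[C@H]1COc2c(cc(OC)c(OC)c2OCOC)C1 | intermediate
20 | 4-hydroxy-2,3-dimethoxy-6-[(S)-chroman-3-yl]phenoxyl-5-yl diradical, chroman substituted as in 18 (not isolated) | [O]c1c(OC)c(OC)c(O)[c]c1[C@H]2COc3c(cc(OC)c(OC)c3OCOC)C2 | intermediate
21 | 2,3-dimethoxy-5-[(S)-6,7-dimethoxy-8-(methoxymethoxy)chroman-3-yl]-1,4-benzoquinone | COC1=C(OC)C(=O)C([C@H]2COc3c(cc(OC)c(OC)c3OCOC)C2)=CC1=O | intermediate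
22 | 5-[(S)-8-hydroxy-6,7-dimethoxychroman-3-yl]-2,3-dimethoxy-1,4-benzoquinone | COC1=C(OC)C(=O)C([C@H]2COc3c(cc(OC)c(OC)c3O)C2)=CC1=O | target

Total step count: 13. Longest linear sequence: 13 steps (1 to 22). Acrolein 9 and dimethyl squarate 16 enter as bought building blocks.

Steps most likely to fail

Risk 1 (step 12). The aryl radical centre of the diradical may take a hydrogen atom from C4 or C2 of the chroman by 1,5-transfer. The ketene may also close to the five-membered ring. Either process diverts material from quinone formation. The fallback is a closed-shell 6π route that sets out from 15 and comes back at 21.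
- 15 is treated with n-BuLi (2.1 equiv, THF, -78 °C) and quenched with water to give the terminal alkyne (S)-3-ethynyl-6,7-dimethoxy-8-(methoxymethoxy)chroman F1.
- Alpha-selective hydroalumination (i-Bu2AlH, Ni(dppp)Cl2 cat., THF, rt) followed by NBS should give (R)-3-(1-bromovinyl)-6,7-dimethoxy-8-(methoxymethoxy)chroman F2.
- Bromine-lithium exchange (t-BuLi, THF, -78 °C) and addition to 16 should give the alkenyl adduct 4-hydroxy-2,3-dimethoxy-4-{1-[(S)-6,7-dimethoxy-8-(methoxymethoxy)chroman-3-yl]vinyl}cyclobut-2-en-1-one F3.
- Heating in toluene (110 °C) leads by 4π opening, 6π electrocyclisation and tautomerisation, without any radical, to the hydroquinone 2,3-dimethoxy-5-[(S)-6,7-dimethoxy-8-(methoxymethoxy)chroman-3-yl]benzene-1,4-diol F4.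
- Ag2O (Et2O, rt) oxidises F4 to 21.

Risk 2 (step 7). Facial discrimination may be incomplete, or turnover may be slow with this oxygen-rich heterocyclic acid. Enantiopurity lost here cannot be restored later. The fallback separates covalent diastereomers; it sets out from 11 and comes back at 13.
- 11 is hydrogenated without stereocontrol (H2, Pd/C, EtOAc) to the racemic 6,7-dimethoxy-8-(methoxymethoxy)chroman-3-carboxylic acid F5.
- F5 is coupled (DCC, DMAP cat., CH2Cl2) with (S)-4-benzyl-2-oxazolidinone.
- The two imides are separated by chromatography or crystallisation into the wanted (S)-4-benzyl-3-[(R)-6,7-dimethoxy-8-(methoxymethoxy)chroman-3-carbonyl]oxazolidin-2-one F6 and its unwanted epimer (S)-4-benzyl-3-[(S)-6,7-dimethoxy-8-(methoxymethoxy)chroman-3-carbonyl]oxazolidin-2-one F7.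
- LiBH4 (THF-MeOH, 0 °C) cleaves F6 reductively to 13, which also makes step 8 unnecessary.

Risk 3 (step 3). The wrong, equally flanked methyl ether at C4 may be cleaved, or demethylation may run on. The fallback demethylates first and brings in the fourth oxygen afterwards; it sets out from 1 and comes back at 6.
- BCl3 (CH2Cl2, rt) converts 1, which has only one flanked methoxy group next to the chelating site, into 2,3-dihydroxy-4-methoxybenzaldehyde F8.
- Bromination (Br2, NaOAc, AcOH) goes para to the C2 hydroxyl and ortho to the methoxy group, giving 5-bromo-2,3-dihydroxy-4-methoxybenzaldehyde F9.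
- Copper-catalysed methoxylation (NaOMe, CuBr, MeOH-DMF, 110 °C, argon) gives 6. This replaces steps 1 to 3.

Further compounds
F1 | step 12 | (S)-3-ethynyl-6,7-dimethoxy-8-(methoxymethoxy)chroman | C#C[C@H]1COc2c(cc(OC)c(OC)c2OCOC)C1
F2 | step 12 | (R)-3-(1-bromovinyl)-6,7-dimethoxy-8-(methoxymethoxy)chroman | C=C(Br)[C@H]1COc2c(cc(OC)c(OC)c2OCOC)C1
F3 | step 12 | 4-hydroxy-2,3-dimethoxy-4-{1-[(S)-6,7-dimethoxy-8-(methoxymethoxy)chroman-3-yl]vinyl}cyclobut-2-en-1-one, both carbinol epimers | COC1=C(OC)C(O)(C(=C)[C@H]2COc3c(cc(OC)c(OC)c3OCOC)C2)C1=O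
F4 | step 12 | 2,3-dimethoxy-5-[(S)-6,7-dimethoxy-8-(methoxymethoxy)chroman-3-yl]benzene-1,4-diol | COc1c(O)cc([C@H]2COc3c(cc(OC)c(OC)c3OCOC)C2)c(O)c1OC
F5 | step 7 | racemic 6,7-dimethoxy-8-(methoxymethoxy)chroman-3-carboxylic acid | OC(=O)C1COc2c(cc(OC)c(OC)c2OCOC)C1
F6 | step 7 | (S)-4-benzyl-3-[(R)-6,7-dimethoxy-8-(methoxymethoxy)chroman-3-carbonyl]oxazolidin-2-one | O=C([C@H]1COc2c(cc(OC)c(OC)c2OCOC)C1)N1[C@@H](Cc2ccccc2)COC1=O
F7 | step 7 | (S)-4-benzyl-3-[(S)-6,7-dimethoxy-8-(methoxymethoxy)chroman-3-carbonyl]oxazolidin-2-one | O=C([C@@H]1COc2c(cc(OC)c(OC)c2OCOC)C1)N1[C@@H](Cc2ccccc2)COC1=O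
F8 | step 3 | 2,3-dihydroxy-4-methoxybenzaldehyde | COc1ccc(C=O)c(O)c1O
F9 | step 3 | 5-bromo-2,3-dihydroxy-4-methoxybenzaldehyde | COc1c(Br)cc(C=O)c(O)c1O
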